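**Retrosynthetic overview**
- Last C–O bond: Yamaguchi ester between the C6 alcohol of the bicyclic core and (2E,4E,6R)-6-hydroxy-6-methylocta-2,4-dienoic acid. The 7,8-alkene (chloranil) and the free 3-OH (desilylation) are revealed after the coupling.
- Core: the C4a–C5 bond (quaternary centre) is made by oxidative para-dearomatisation of a 3,4-disubstituted phenol by its tethered silyl enol ether, using a chiral diacetoxy-λ3-iodane that turns the phenol ring into a vinylogous enolonium. The 3-oxygen then comes from 1,4-hydrosilylation/Rubottom oxidation, the C6 alcohol from LiBH(s-Bu)3.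
- Cyclisation substrate: Heck reaction of 3-bromo-4-methylphenol with penta-1,4-dien-3-ol, then 1,4-hydrosilylation to the Z enol ether.
- Acid: (S)-2-methylglycidol + MeMgBr/CuI, Parikh–Doering oxidation, vinylogous Horner–Wadsworth–Emmons olefination with in-flask saponification.
- Ring order: ring B (the hydroxy-enone ring) is the benzene ring of the bromophenol from the start; ring A (the ester-bearing ring) closes in the dearomatisation.

Assumption: the (R,R)-iodane is taken to deliver the (4aR)-dione; were the sense reversed, the (S,S)-antipode would be used with no other change.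

**Route**

Step 1
Reactants: 1 3-bromo-4-methylphenol; 2 penta-1,4-dien-3-ol
Product: 3 5-(5-hydroxy-2-methylphenyl)pent-1-en-3-one
Conditions: Pd(OAc)2 (5 mol%), n-Bu4NCl, NaHCO3, DMF, 70 °C, 2 (3 equiv)
Reagents that add atoms: none
Why: Heck arylation of an allylic alcohol (Jeffery conditions), in which β-hydride elimination toward the carbinol gives the enol and hence the ketone while the second vinyl group survives as a vinyl ketone; no stereocentre is formed.

Step 2
Reactants: 3 5-(5-hydroxy-2-methylphenyl)pent-1-en-3-one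
Product: 4 triethyl{[(2Z)-5-{2-methyl-5-[(triethylsilyl)oxy]phenyl}pent-2-en-3-yl]oxy}silane
Conditions: Et3SiH (2.4 equiv), RhCl(PPh3)3 (1 mol%), THF, 50 °C
Reagents that add atoms: triethylsilane CC[SiH](CC)CC
Why: Rhodium-catalysed 1,4-hydrosilylation of the s-cis vinyl ketone gives the Z silyl enol ether regiospecifically on the C-methyl side, and the same catalyst couples Et3SiH dehydrogenatively with the phenol, so the next step releases no Brønsted acid.

Step 3
Reactants: 4 triethyl{[(2Z)-5-{2-methyl-5-[(triethylsilyl)oxy]phenyl}pent-2-en-3-yl]oxy}silane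
Product: 5 (4aR,5R)-4a,5-dimethyl-7,8-dihydronaphthalene-2,6(4aH,5H)-dione
Conditions: (R,R)-ArI(OAc)2 (1.1 equiv; Ar = 2,6-bis[1-(mesitylamino)-1-oxopropan-2-yloxy]phenyl), CH2Cl2/CF3CH2OH 4:1, −40 °C
Reagents that add atoms: none
Why: Proposed new method: ligand exchange of the aryl silyl ether on the chiral trivalent-iodine reagent gives an O-bound aryloxy-λ3-iodane whose para carbon (normally nucleophilic) is now an electrophile, a doubly vinylogous enolonium, and the tethered Z enol ether attacks it through a chair-like 6-(enolendo) transition state (enol methyl equatorial, hence cis to the angular methyl) while the lactamide arms shield one ring face to fix 4aR, the tertiary, methyl-bearing para position being preferred over the open ortho position; the closest known reaction types are the achiral PhI(OAc)2-type oxidative para-dearomatisation of phenols and phenol silyl ethers by tethered silyl enol ethers and the enantioselective hydroxylative para-dearomatisation of 3,4-disubstituted phenols by chiral aryl-λ3-iodanes.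

Step 4
Reactants: 5 (4aR,5R)-4a,5-dimethyl-7,8-dihydronaphthalene-2,6(4aH,5H)-dione
Product: 7 (3R,4aR,5R)-4a,5-dimethyl-3-[(triethylsilyl)oxy]-4,4a,7,8-tetrahydronaphthalene-2,6(3H,5H)-dione, via silyl dienol ether 6 (not isolated)
Conditions: Et3SiH (1.1 equiv), RhCl(PPh3)3 (2 mol%), PhMe, 40 °C; then DMDO, acetone, −40 → 0 °C
Reagents that add atoms: triethylsilane CC[SiH](CC)CC; dimethyldioxirane CC1(C)OO1
Why: 1,4-Hydrosilylation puts hydride on C4, the only β-carbon of the cross-conjugated dienone that is not fully substituted, and Rubottom oxidation of the resulting 2-silyloxy diene epoxidises the enol ether bond anti to the angular methyl, 1,4-silyl migration then giving the 3R silyloxy ketone (oxygen equatorial, trans to the angular methyl).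

Step 5
Reactants: 7 (3R,4aR,5R)-4a,5-dimethyl-3-[(triethylsilyl)oxy]-4,4a,7,8-tetrahydronaphthalene-2,6(3H,5H)-dione
Product: 8 (3R,4aR,5R,6S)-6-hydroxy-4a,5-dimethyl-3-[(triethylsilyl)oxy]-4,4a,5,6,7,8-hexahydronaphthalen-2(3H)-one
Conditions: LiBH(s-Bu)3 (1.05 equiv), THF, −78 °C; H2O
Reagents that add atoms: none
Why: The bulky borohydride reduces the saturated cyclohexanone much faster than the β,β-disubstituted enone and attacks equatorially, anti to the axial angular methyl, giving the axial 6S alcohol cis to both methyls (diastereoselective ketone reduction).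

Step 6
Reactants: 9 (S)-2-methylglycidol
Product: 10 (R)-2-methylbutane-1,2-diol
Conditions: MeMgBr (3 equiv), CuI (10 mol%), THF, −30 → 0 °C; H2O
Reagents that add atoms: methylmagnesium bromide C[Mg]Br
Why: Copper-catalysed Grignard opening of the 2,2-disubstituted epoxide at its CH2 carbon (SN2) leaves the stereocentre untouched; the ring CH2 becomes the ethyl group, so the descriptor changes from S to R by priority only.

Step 7
Reactants: 10 (R)-2-methylbutane-1,2-diol
Product: 11 (R)-2-hydroxy-2-methylbutanal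
Conditions: SO3·pyridine, DMSO, Et3N, CH2Cl2, 0 °C
Reagents that add atoms: none
Why: Parikh–Doering oxidation takes the primary alcohol to the aldehyde without touching the tertiary alcohol, and the product has no α-hydrogen to epimerise.

Step 8
Reactants: 11 (R)-2-hydroxy-2-methylbutanal; 12 triethyl 4-phosphonocrotonate
Product: 14 (2E,4E,6R)-6-hydroxy-6-methylocta-2,4-dienoic acid, via ethyl ester 13 (not isolated)
Conditions: LiN(SiMe3)2 (2.1 equiv), THF, −78 → 0 °C; then LiOH, H2O/MeOH, rt; 1 M HCl to pH 3, 0 °C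
Reagents that add atoms: lithium hydroxide [Li+].[OH-]
Why: Vinylogous Horner–Wadsworth–Emmons olefination forms the new 4,5-alkene E and keeps the 2,3-alkene E, and hydroxide saponifies the ethyl ester in the same flask.

Step 9
Reactants: 14 (2E,4E,6R)-6-hydroxy-6-methylocta-2,4-dienoic acid; 8 (3R,4aR,5R,6S)-6-hydroxy-4a,5-dimethyl-3-[(triethylsilyl)oxy]-4,4a,5,6,7,8-hexahydronaphthalen-2(3H)-one
Product: 16 (1R,2S,7R,8aR)-1,8a-dimethyl-6-oxo-7-[(triethylsilyl)oxy]-1,2,3,4,6,7,8,8a-octahydronaphthalen-2-yl (2E,4E,6R)-6-hydroxy-6-methylocta-2,4-dienoate, via mixed anhydride 15 (not isolated)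
Conditions: 2,4,6-Cl3C6H2COCl, Et3N, THF, rt; then 8, DMAP, PhMe, 40 °C
Reagents that add atoms: none
Why: Yamaguchi esterification acylates the only free secondary alcohol with retention (the tertiary alcohol of the acid is inert and the 3-oxygen is silylated), the mixed anhydride/DMAP pair being suited to the hindered axial alcohol.

Step 10
Reactants: 16 (1R,2S,7R,8aR)-1,8a-dimethyl-6-oxo-7-[(triethylsilyl)oxy]-1,2,3,4,6,7,8,8a-octahydronaphthalen-2-yl (2E,4E,6R)-6-hydroxy-6-methylocta-2,4-dienoate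
Product: 17 (1R,2S,7R,8aR)-1,8a-dimethyl-6-oxo-7-[(triethylsilyl)oxy]-1,2,6,7,8,8a-hexahydronaphthalen-2-yl (2E,4E,6R)-6-hydroxy-6-methylocta-2,4-dienoate
Conditions: chloranil (1.5 equiv), t-BuOH, reflux
Reagents that add atoms: none
Why: Quinone dehydrogenation of the enone through its extended dienol removes the γ and δ hydrogens and gives the linear dienone, as in the conversion of 4-en-3-ones into 4,6-dien-3-ones; no stereocentre is touched and the tertiary alcohol has no carbinol hydrogen to lose.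

Step 11
Reactants: 17 (1R,2S,7R,8aR)-1,8a-dimethyl-6-oxo-7-[(triethylsilyl)oxy]-1,2,6,7,8,8a-hexahydronaphthalen-2-yl (2E,4E,6R)-6-hydroxy-6-methylocta-2,4-dienoate
Product: 18 (1R,2S,7R,8aR)-7-hydroxy-1,8a-dimethyl-6-oxo-1,2,6,7,8,8a-hexahydronaphthalen-2-yl (2E,4E,6R)-6-hydroxy-6-methylocta-2,4-dienoate
Conditions: HF·pyridine, pyridine/THF, 0 °C
Reagents that add atoms: none
Why: Buffered fluoride desilylation frees the α-ketol without epimerising it (the equatorial hydroxyl is also the thermodynamic one) and without ionising the tertiary allylic alcohol.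

**Compound list**
1 | 3-bromo-4-methylphenol | Cc1ccc(O)cc1Br | starting material
2 | penta-1,4-dien-3-ol | C=CC(O)C=C | starting material
3 | 5-(5-hydroxy-2-methylphenyl)pent-1-en-3-one | C=CC(=O)CCc1cc(O)ccc1C | intermediate
4 | triethyl{[(2Z)-5-{2-methyl-5-[(triethylsilyl)oxy]phenyl}pent-2-en-3-yl]oxy}silane | C/C=C(\O[Si](CC)(CC)CC)CCc1cc(O[Si](CC)(CC)CC)ccc1C | intermediate
5 | (4aR,5R)-4a,5-dimethyl-7,8-dihydronaphthalene-2,6(4aH,5H)-dione | O=C1CCC2=CC(=O)C=C[C@]2(C)[C@H]1C | intermediate
6 | (4aR,5R)-4a,5-dimethyl-2-[(triethylsilyl)oxy]-4,4a,7,8-tetrahydronaphthalen-6(5H)-one | O=C1CCC2=CC(O[Si](CC)(CC)CC)=CC[C@]2(C)[C@H]1C | intermediate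
7 | (3R,4aR,5R)-4a,5-dimethyl-3-[(triethylsilyl)oxy]-4,4a,7,8-tetrahydronaphthalene-2,6(3H,5H)-dione | O=C1CCC2=CC(=O)[C@H](O[Si](CC)(CC)CC)C[C@]2(C)[C@H]1C | intermediate
8 | (3R,4aR,5R,6S)-6-hydroxy-4a,5-dimethyl-3-[(triethylsilyl)oxy]-4,4a,5,6,7,8-hexahydronaphthalen-2(3H)-one | O[C@H]1CCC2=CC(=O)[C@H](O[Si](CC)(CC)CC)C[C@]2(C)[C@H]1C | intermediate
9 | (S)-2-methylglycidol, [(2S)-2-methyloxiran-2-yl]methanol | C[C@]1(CO)CO1 | starting material
10 | (R)-2-methylbutane-1,2-diol | CC[C@@](C)(O)CO | intermediate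
11 | (R)-2-hydroxy-2-methylbutanal | CC[C@@](C)(O)C=O | intermediate
12 | triethyl 4-phosphonocrotonate, ethyl (2E)-4-(diethoxyphosphoryl)but-2-enoate | CCOC(=O)/C=C/CP(=O)(OCC)OCC | starting material
13 | ethyl (2E,4E,6R)-6-hydroxy-6-methylocta-2,4-dienoate | CC[C@@](C)(O)/C=C/C=C/C(=O)OCC | intermediate
14 | (2E,4E,6R)-6-hydroxy-6-methylocta-2,4-dienoic acid | CC[C@@](C)(O)/C=C/C=C/C(=O)O | intermediate
15 | (2E,4E,6R)-6-hydroxy-6-methylocta-2,4-dienoic 2,4,6-trichlorobenzoic anhydride | CC[C@@](C)(O)/C=C/C=C/C(=O)OC(=O)c1c(Cl)cc(Cl)cc1Cl | intermediate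
16 | (1R,2S,7R,8aR)-1,8a-dimethyl-6-oxo-7-[(triethylsilyl)oxy]-1,2,3,4,6,7,8,8a-octahydronaphthalen-2-yl (2E,4E,6R)-6-hydroxy-6-methylocta-2,4-dienoate | CC[C@@](C)(O)/C=C/C=C/C(=O)O[C@H]1CCC2=CC(=O)[C@H](O[Si](CC)(CC)CC)C[C@]2(C)[C@H]1C | intermediate
17 | (1R,2S,7R,8aR)-1,8a-dimethyl-6-oxo-7-[(triethylsilyl)oxy]-1,2,6,7,8,8a-hexahydronaphthalen-2-yl (2E,4E,6R)-6-hydroxy-6-methylocta-2,4-dienoate | CC[C@@](C)(O)/C=C/C=C/C(=O)O[C@H]1C=CC2=CC(=O)[C@H](O[Si](CC)(CC)CC)C[C@]2(C)[C@H]1C | intermediate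
18 | (1R,2S,7R,8aR)-7-hydroxy-1,8a-dimethyl-6-oxo-1,2,6,7,8,8a-hexahydronaphthalen-2-yl (2E,4E,6R)-6-hydroxy-6-methylocta-2,4-dienoate | CC[C@@](C)(O)/C=C/C=C/C(=O)O[C@H]1C=CC2=CC(=O)[C@H](O)C[C@]2(C)[C@H]1C | target

**Step count**
Total: 11 steps. Longest linear sequence: 8 steps (1, 2, 3, 4, 5, 9, 10, 11); the acid arm is 3 steps (6, 7, 8).

**Steps most likely to fail, with fallbacks**

Step 3. The enantio-induction by the chiral iodane with a carbon nucleophile is unproven, and attack at the open ortho position (giving a tetralone) may compete. Fallback: give up reagent control and resolve later. Setting out from 4, plain PhI(OAc)2 in CF3CH2OH gives the racemic dione, that is 5 together with (4aS,5S)-4a,5-dimethyl-7,8-dihydronaphthalene-2,6(4aH,5H)-dione F1. The racemate is carried through the hydrosilylation/Rubottom sequence unchanged, so that 7 is accompanied by (3S,4aS,5S)-4a,5-dimethyl-3-[(triethylsilyl)oxy]-4,4a,7,8-tetrahydronaphthalene-2,6(3H,5H)-dione F3, formed through (4aS,5S)-4a,5-dimethyl-2-[(triethylsilyl)oxy]-4,4a,7,8-tetrahydronaphthalen-6(5H)-one F2. The borohydride is then replaced by an NADPH-dependent ketoreductase (chosen by screening a commercial panel, i-PrOH for cofactor recycling) that reduces only the (3R,4aR,5R)-ketone. The route is rejoined at 8 and F3 is separated unchanged.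

Step 10. Hydride abstraction next to the acyloxy-bearing carbon may be slow, and the silyloxy ketone side may be over-oxidised. Fallback: make the alkene by selenoxide elimination before the ester is formed. Setting out from 7, LiN(i-Pr)2 then PhSeBr at −78 °C selenenylates the CH2 next to the saturated ketone to give (3R,4aR,5R)-4a,5-dimethyl-7-(phenylselanyl)-3-[(triethylsilyl)oxy]-4,4a,7,8-tetrahydronaphthalene-2,6(3H,5H)-dione F4. LiBH(s-Bu)3 at −78 °C gives (3R,4aR,5R,6R)-6-hydroxy-4a,5-dimethyl-7-(phenylselanyl)-3-[(triethylsilyl)oxy]-4,4a,5,6,7,8-hexahydronaphthalen-2(3H)-one F5. H2O2/pyridine at 0 °C oxidises selenium, and the selenoxide eliminates syn, away from the carbinol, to (3R,4aR,5R,6S)-6-hydroxy-4a,5-dimethyl-3-[(triethylsilyl)oxy]-4,4a,5,6-tetrahydronaphthalen-2(3H)-one F6. Yamaguchi esterification of F6 with 14 then gives 17, where the route is rejoined.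

Step 1. The vinyl ketone product can undergo a second arylation or polymerise under the Heck conditions. Fallback: build the vinyl ketone from a Weinreb amide. Setting out from 1, Heck coupling with N-methoxy-N-methylacrylamide (Pd(OAc)2, P(o-tol)3, Et3N, MeCN, 80 °C) gives (2E)-3-(5-hydroxy-2-methylphenyl)-N-methoxy-N-methylprop-2-enamide F7. Hydrogenation (H2, Pd/C, EtOAc) gives 3-(5-hydroxy-2-methylphenyl)-N-methoxy-N-methylpropanamide F8. CH2=CHMgBr (2.5 equiv, THF, 0 °C, inverse quench into cold aqueous HCl) converts the amide into 3, where the route is rejoined.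

**Further compounds**
F1 | step 3 | (4aS,5S)-4a,5-dimethyl-7,8-dihydronaphthalene-2,6(4aH,5H)-dione | O=C1CCC2=CC(=O)C=C[C@@]2(C)[C@@H]1C
F2 | step 3 | (4aS,5S)-4a,5-dimethyl-2-[(triethylsilyl)oxy]-4,4a,7,8-tetrahydronaphthalen-6(5H)-one | O=C1CCC2=CC(O[Si](CC)(CC)CC)=CC[C@@]2(C)[C@@H]1C
F3 | step 3 | (3S,4aS,5S)-4a,5-dimethyl-3-[(triethylsilyl)oxy]-4,4a,7,8-tetrahydronaphthalene-2,6(3H,5H)-dione | O=C1CCC2=CC(=O)[C@@H](O[Si](CC)(CC)CC)C[C@@]2(C)[C@@H]1C
F4 | step 10 | (3R,4aR,5R)-4a,5-dimethyl-7-(phenylselanyl)-3-[(triethylsilyl)oxy]-4,4a,7,8-tetrahydronaphthalene-2,6(3H,5H)-dione (C7 epimers) | O=C1C([Se]c3ccccc3)CC2=CC(=O)[C@H](O[Si](CC)(CC)CC)C[C@]2(C)[C@H]1C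
F5 | step 10 | (3R,4aR,5R,6R)-6-hydroxy-4a,5-dimethyl-7-(phenylselanyl)-3-[(triethylsilyl)oxy]-4,4a,5,6,7,8-hexahydronaphthalen-2(3H)-one (C7 epimers) | O[C@H]1C([Se]c3ccccc3)CC2=CC(=O)[C@H](O[Si](CC)(CC)CC)C[C@]2(C)[C@H]1C
F6 | step 10 | (3R,4aR,5R,6S)-6-hydroxy-4a,5-dimethyl-3-[(triethylsilyl)oxy]-4,4a,5,6-tetrahydronaphthalen-2(3H)-one | O[C@H]1C=CC2=CC(=O)[C@H](O[Si](CC)(CC)CC)C[C@]2(C)[C@H]1C
F7 | step 1 | (2E)-3-(5-hydroxy-2-methylphenyl)-N-methoxy-N-methylprop-2-enamide | CON(C)C(=O)/C=C/c1cc(O)ccc1C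
F8 | step 1 | 3-(5-hydroxy-2-methylphenyl)-N-methoxy-N-methylpropanamide | CON(C)C(=O)CCc1cc(O)ccc1C
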